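**Retrosynthetic overview**
- Target 14 is a cis-epoxyquinol: a cyclohex-2-enone (C1–C6) fused to an oxirane (C1–O7–C6). The six-membered ring is cut in a [3+3] sense at C1–C2 (oxirane carbon to ketone carbon) and at C4–C5 (enone β-carbon to carbinol carbon).
- Enabling feature: ketone C2 and carbinol C5 are 1,4-related across C3=C4 (a γ-hydroxy enone), so C4 and the aldehyde carbon C5 have like polarity. A nitro group on C4 reverses the polarity and then leaves as nitrite to create C3=C4, while the tin-bearing oxirane carbon C1 accepts the acyl carbon C2.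
- Fragments: stannyl epoxy aldehyde 7 (C1, C6, C5 and the farnesyl chain) from propargyl alcohol and farnesyl bromide; nitro thioester 11 (C2, C3, C4 and the ethyl group) from (E)-pent-2-enal.
- Ring order: the oxirane is made first (step 3, fixes C1 and C6); the carbocycle is closed last (step 8), which also sets C5 and gives 14 without protecting groups.

Key step: step 8

Remark: 9–13 are carried as mixtures at the nitro-bearing carbon, which becomes sp2 in step 8; the facial sense of step 3 is assigned by the usual rule for primary allylic alcohols and should be confirmed on 6.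

Step 1
Reactants: 1 prop-2-yn-1-ol; 2 (2E,6E)-farnesyl bromide
Product: 3 (5E,9E)-6,10,14-trimethylpentadeca-5,9,13-trien-2-yn-1-ol
Conditions: CuI (10 mol %), K2CO3, n-Bu4NCl (cat.), DMF, rt
Reagents that add atoms: none
Why: Copper-catalysed SN2 alkynylation of the primary allylic bromide by the copper acetylide formed in situ should give the skipped enyne with the (2E,6E) geometry of the farnesyl unit untouched.

Step 2
Reactants: 3 (5E,9E)-6,10,14-trimethylpentadeca-5,9,13-trien-2-yn-1-ol
Product: 5 (2Z,5E,9E)-6,10,14-trimethyl-3-(tributylstannyl)pentadeca-2,5,9,13-tetraen-1-ol, via cyclic alkenylalanate 4 (not isolated)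
Conditions: NaAlH2(OCH2CH2OMe)2, THF, 0 °C to rt; then Bu3SnOTf, −78 °C to rt; aqueous Rochelle salt
Reagents that add atoms: tributyltin trifluoromethanesulfonate, CCCC[Sn](CCCC)(CCCC)OS(=O)(=O)C(F)(F)F
Why: Hydroxyl-directed trans-hydroalumination of the propargylic alcohol puts hydride on C2 and aluminium on C3 in a five-membered alkoxyalanate, and aluminium-to-tin transmetalation with retention then fixes the (Z)-alkenylstannane in which tin and the carbinol carbon are cis, as the ketone carbon and C5 must later be on the oxirane.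

Step 3
Reactants: 5 (2Z,5E,9E)-6,10,14-trimethyl-3-(tributylstannyl)pentadeca-2,5,9,13-tetraen-1-ol
Product: 6 [(2R,3S)-3-(tributylstannyl)-3-[(2E,6E)-3,7,11-trimethyldodeca-2,6,10-trien-1-yl]oxiran-2-yl]methanol
Conditions: Ti(Oi-Pr)4 (10 mol %), D-(−)-diethyl tartrate (12 mol %), t-BuOOH, 4 Å MS, CH2Cl2, −20 °C
Reagents that add atoms: tert-butyl hydroperoxide, CC(C)(C)OO
Why: Sharpless asymmetric epoxidation is chemoselective for the allylic alcohol over the three isolated trisubstituted alkenes and stereospecific, and with D-(−)-tartrate oxygen should be delivered to the face that gives the (2R,3S) epoxide, which sets C1 and C6 of the target.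

Step 4
Reactants: 6 [(2R,3S)-3-(tributylstannyl)-3-[(2E,6E)-3,7,11-trimethyldodeca-2,6,10-trien-1-yl]oxiran-2-yl]methanol
Product: 7 (2R,3S)-3-(tributylstannyl)-3-[(2E,6E)-3,7,11-trimethyldodeca-2,6,10-trien-1-yl]oxirane-2-carbaldehyde
Conditions: Dess–Martin periodinane, NaHCO3, CH2Cl2, 0 °C
Reagents that add atoms: none
Why: Buffered Dess–Martin oxidation is a mild alcohol-to-aldehyde oxidation that should leave the oxirane, the carbon–tin bond and the alkenes intact and cannot over-oxidise.

Step 5
Reactants: 8 (E)-pent-2-enal
Product: 9 3-nitropentanal (racemic)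
Conditions: NaNO2, AcOH, THF–H2O, 0 °C
Reagents that add atoms: sodium nitrite, [Na+].[O-]N=O
Why: Michael addition of nitrous acid (from nitrite and acetic acid) to the enal places a nitro group on the β-carbon, the polarity-reversing group that lets this carbon act as a nucleophile in step 8.

Step 6
Reactants: 9 3-nitropentanal
Product: 10 3-nitropentanoic acid (racemic)
Conditions: NaClO2, NaH2PO4, 2-methyl-2-butene, t-BuOH–H2O, 0 °C to rt
Reagents that add atoms: sodium chlorite, [Na+].[O-]Cl=O
Why: Pinnick oxidation converts the aldehyde into the acid at mildly acidic pH, so base-induced loss of nitrous acid from the β-nitro carbonyl compound is avoided.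

Step 7
Reactants: 10 3-nitropentanoic acid
Product: 11 S-phenyl 3-nitropentanethioate (racemic)
Conditions: PhSH, DCC, DMAP (5 mol %), CH2Cl2, 0 °C
Reagents that add atoms: thiophenol, Sc1ccccc1
Why: Steglich-type carbodiimide thioesterification gives the S-phenyl thioester needed as acyl partner for the neutral cross-coupling, with low temperature and only catalytic DMAP to keep elimination of nitrous acid in check.

Step 8
Reactants: 7 (2R,3S)-3-(tributylstannyl)-3-[(2E,6E)-3,7,11-trimethyldodeca-2,6,10-trien-1-yl]oxirane-2-carbaldehyde; 11 S-phenyl 3-nitropentanethioate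
Product: 14 (1R,5R,6R)-4-ethyl-5-hydroxy-1-[(2E,6E)-3,7,11-trimethyldodeca-2,6,10-trien-1-yl]-7-oxabicyclo[4.1.0]hept-3-en-2-one, via nitro keto aldehyde 12 (not isolated), via nitro aldol 13 (not isolated)
Conditions: Pd2(dba)3 (5 mol %), P(2-furyl)3 (20 mol %), CuO2PPh2 (1.5 equiv), THF, 40 °C; then dilute with THF, LiCl (3 equiv), DBU (1.5 equiv), −20 to 0 °C
Reagents that add atoms: none
Why: Proposed new method: under neutral Liebeskind–Srogl conditions the acylpalladium formed from thioester 11 should accept the oxiranyl group of 7 from tin with retention, making the C1–C2 bond while the aldehyde and the nitroalkane are left alone; the closest known reaction types are the copper-assisted, stereoretentive acylation of α-alkoxyalkylstannanes and the thioester–organostannane ketone synthesis, and the oxirane carbon, like a cyclopropyl carbon, has high s-character and should transfer in preference to butyl. DBU then converts 12 fully into the nitronate (the nitro-bearing carbon is the most acidic site by several pK units), which adds to the aldehyde in a 6-exo-trig Henry closure, the only ring closed in this step; this is the like-polarity union of enone β-carbon C4 with carbinol carbon C5. The new stereocentre C5 is controlled by the fixed oxirane centre C6: lithium chelation between the aldehyde and oxirane oxygens should place the hydroxyl cis to the oxirane oxygen (5R). The tertiary β-nitro ketone 13 then loses nitrite by E1cB to give the C3=C4 enone, so the nitro group is a traceless activating group and the mixture at its carbon is of no consequence. The selectivities needed are oxiranyl over butyl transfer, ring closure before elimination (secured because a nitronate is not a leaving group, so nitrite can only be lost after the C–C bond is formed) and cis over trans at C5 (to be secured by chelation, with cold, weak base because the product is base-sensitive).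

**Compound list**
1 | prop-2-yn-1-ol (propargyl alcohol) | C#CCO | starting material
2 | (2E,6E)-1-bromo-3,7,11-trimethyldodeca-2,6,10-triene (farnesyl bromide) | BrC/C=C(\C)CC/C=C(\C)CCC=C(C)C | starting material
3 | (5E,9E)-6,10,14-trimethylpentadeca-5,9,13-trien-2-yn-1-ol | OCC#CC/C=C(\C)CC/C=C(\C)CCC=C(C)C | intermediate
4 | sodium cyclic alkenylalanate: five-membered O–Al–C chelate of the (2Z)-3-alumino allylic alkoxide, two 2-methoxyethoxy groups on aluminium | [Na+].COCCO[Al-]1(OCCOC)OCC=C1C/C=C(\C)CC/C=C(\C)CCC=C(C)C | intermediate (not isolated)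
5 | (2Z,5E,9E)-6,10,14-trimethyl-3-(tributylstannyl)pentadeca-2,5,9,13-tetraen-1-ol | OC/C=C(\[Sn](CCCC)(CCCC)CCCC)C/C=C(\C)CC/C=C(\C)CCC=C(C)C | intermediate
6 | [(2R,3S)-3-(tributylstannyl)-3-[(2E,6E)-3,7,11-trimethyldodeca-2,6,10-trien-1-yl]oxiran-2-yl]methanol | CCCC[Sn](CCCC)(CCCC)[C@]1(C/C=C(\C)CC/C=C(\C)CCC=C(C)C)O[C@@H]1CO | intermediate
7 | (2R,3S)-3-(tributylstannyl)-3-[(2E,6E)-3,7,11-trimethyldodeca-2,6,10-trien-1-yl]oxirane-2-carbaldehyde | CCCC[Sn](CCCC)(CCCC)[C@]1(C/C=C(\C)CC/C=C(\C)CCC=C(C)C)O[C@@H]1C=O | intermediate
8 | (E)-pent-2-enal | CC/C=C/C=O | starting material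
9 | 3-nitropentanal (racemic) | CCC(CC=O)[N+](=O)[O-] | intermediate
10 | 3-nitropentanoic acid (racemic) | CCC(CC(=O)O)[N+](=O)[O-] | intermediate
11 | S-phenyl 3-nitropentanethioate (racemic) | CCC(CC(=O)Sc1ccccc1)[N+](=O)[O-] | intermediate
12 | (2S,3R)-3-(3-nitropentanoyl)-3-[(2E,6E)-3,7,11-trimethyldodeca-2,6,10-trien-1-yl]oxirane-2-carbaldehyde (both epimers at the nitro carbon) | CCC(CC(=O)[C@]1(C/C=C(\C)CC/C=C(\C)CCC=C(C)C)O[C@@H]1C=O)[N+](=O)[O-] | intermediate (not isolated)
13 | (1R,5R,6R)-4-ethyl-5-hydroxy-4-nitro-1-[(2E,6E)-3,7,11-trimethyldodeca-2,6,10-trien-1-yl]-7-oxabicyclo[4.1.0]heptan-2-one (both C4 epimers) | CCC1([N+](=O)[O-])CC(=O)[C@]2(C/C=C(\C)CC/C=C(\C)CCC=C(C)C)O[C@@H]2[C@@H]1O | intermediate (not isolated)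
14 | (1R,5R,6R)-4-ethyl-5-hydroxy-1-[(2E,6E)-3,7,11-trimethyldodeca-2,6,10-trien-1-yl]-7-oxabicyclo[4.1.0]hept-3-en-2-one | CCC1=CC(=O)[C@]2(C/C=C(\C)CC/C=C(\C)CCC=C(C)C)O[C@@H]2[C@@H]1O | target

Total step count: 8. Longest linear sequence: 5 steps (steps 1, 2, 3, 4 and 8); steps 5–7 form the second branch.

**Steps most likely to fail**

1. Step 8 (proposed new method). Three processes may go wrong: transfer of the oxiranyl group from tin to the acylpalladium may fail (butyl transfer, protodestannylation or opening of the metalated oxirane); nitrous acid may be lost before the ring closes; and facial selectivity in the nitronate addition to the aldehyde may be poor. The fallback uses known reaction types, sets out from 6 and 8, and returns at 12 and from there at 14. Alcohol 6 is silylated (TBSCl, imidazole, DMF) to the tert-butyldimethylsilyl ether F1. Tin–lithium exchange (n-BuLi, TMEDA, THF, −90 °C) should give the configurationally stable oxiranyllithium F2, which adds to the aldehyde of 8 to give the allylic alcohol F3 as carbinol epimers. Bu4NF removes the silyl group to give the diol F4, and Dess–Martin oxidation of both hydroxyls gives the enone aldehyde F5. Conjugate addition of nitrous acid (NaNO2, AcOH) to the enone gives 12, now isolated, which is cyclised with LiCl/DBU as in step 8. If that closure delivers mainly the trans epoxy alcohol F6, it is inverted by a Mitsunobu reaction (4-nitrobenzoic acid, PPh3, DIAD) to the 4-nitrobenzoate F7, whose methanolysis (K2CO3, MeOH) gives 14.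

2. Step 3. Oxygen transfer to the hindered (Z)-trisubstituted stannyl alkene may be slow or poorly face-selective, and the titanium Lewis acid may promote destannylative opening of the epoxy stannane. The fallback sets out from 5 and returns at 6, replacing asymmetric catalysis by resolution. Hydroxyl-directed epoxidation with VO(acac)2 and t-BuOOH gives the racemic cis epoxy alcohol F8. Lipase-catalysed acetylation (Burkholderia cepacia lipase, vinyl acetate) then resolves it: the unwanted enantiomer is removed as the acetate F9 and 6 is recovered as the unreacted alcohol.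

3. Step 2. Aluminium-to-tin exchange at the hindered alkenylalanate may be incomplete, with protonolysis to the tin-free allylic alcohol on work-up. The fallback sets out from 3 and returns at 5. The same hydroalumination is quenched with iodine at −78 °C to give the (Z)-vinyl iodide F10, and Pd(PPh3)4-catalysed stannylation with (Bu3Sn)2 in toluene then gives 5.

**Further compounds**
F1 | step 8 | tert-butyldimethylsilyl ether of 6 (oxirane configuration as in 6) | CCCC[Sn](CCCC)(CCCC)[C@]1(C/C=C(\C)CC/C=C(\C)CCC=C(C)C)O[C@@H]1CO[Si](C)(C)C(C)(C)C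
F2 | step 8 | oxiranyllithium from F1 (lithium in place of tributylstannyl, configuration retained) | [Li][C@]1(C/C=C(\C)CC/C=C(\C)CCC=C(C)C)O[C@@H]1CO[Si](C)(C)C(C)(C)C
F3 | step 8 | (E)-1-[3-(tert-butyldimethylsilyloxymethyl)-2-farnesyloxiran-2-yl]pent-2-en-1-ol (carbinol epimers, oxirane configuration as in 6) | CC/C=C/C(O)[C@]1(C/C=C(\C)CC/C=C(\C)CCC=C(C)C)O[C@@H]1CO[Si](C)(C)C(C)(C)C
F4 | step 8 | (E)-1-[2-farnesyl-3-(hydroxymethyl)oxiran-2-yl]pent-2-en-1-ol (carbinol epimers) | CC/C=C/C(O)[C@]1(C/C=C(\C)CC/C=C(\C)CCC=C(C)C)O[C@@H]1CO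
F5 | step 8 | 3-farnesyl-3-[(E)-pent-2-enoyl]oxirane-2-carbaldehyde (oxirane configuration as in 12) | CC/C=C/C(=O)[C@]1(C/C=C(\C)CC/C=C(\C)CCC=C(C)C)O[C@@H]1C=O
F6 | step 8 | (1R,5S,6R) epimer of 14 (hydroxyl trans to the oxirane oxygen) | CCC1=CC(=O)[C@]2(C/C=C(\C)CC/C=C(\C)CCC=C(C)C)O[C@@H]2[C@H]1O
F7 | step 8 | 4-nitrobenzoate of 14 | CCC1=CC(=O)[C@]2(C/C=C(\C)CC/C=C(\C)CCC=C(C)C)O[C@@H]2[C@@H]1OC(=O)c3ccc(cc3)[N+](=O)[O-]
F8 | step 3 | racemic 6 (tributylstannyl and hydroxymethyl cis on the oxirane) | CCCC[Sn](CCCC)(CCCC)C1(C/C=C(\C)CC/C=C(\C)CCC=C(C)C)OC1CO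
F9 | step 3 | acetate of the enantiomer of 6 | CCCC[Sn](CCCC)(CCCC)[C@@]1(C/C=C(\C)CC/C=C(\C)CCC=C(C)C)O[C@H]1COC(C)=O
F10 | step 2 | (2Z,5E,9E)-3-iodo-6,10,14-trimethylpentadeca-2,5,9,13-tetraen-1-ol | OC/C=C(\I)C/C=C(\C)CC/C=C(\C)CCC=C(C)C
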